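The earlier runs and the new flask are simulated for substances that don't exist; noise was put on by code.

Where two nucleophiles draw on one intermediate, each at a rate proportional to its own free amount, and nothing else consumes them, one number stays constant through a run: the logarithm of the fraction of second nucleophile left, divided by the same logarithm for first nucleophile.

| setting | noon | autumn | north-west | east | south |
|---|---|---|---|---|---|
| substrate | 0.10 M | 0.10 M | 0.10 M | 0.10 M | 0.10 M |
| first nucleophile | 1.1 equiv | 1.1 equiv | 1.10 equiv | 1.10 equiv | 1.10 equiv |
| second nucleophile | 0.67 equiv | 2.3 equiv | 0.900 equiv | 1.40 equiv | 2.00 equiv |
| remark | run made earlier | run made earlier |  |  |  |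
| time |  |  | 2.0 h | 2.0 h | 2.0 h |

| run | time / min | intermediate / % | substrate / % | other capture product / % | side product / % | target / % |
|---|---|---|---|---|---|---|
| noon | 12.0 | 0 | 0.4 | 34.7 | 11.0 | 54.5 |
| noon | 25.0 | 0 | 0 | 34.9 | 11.4 | 54.3 |
| noon | 40.0 | 0.2 | 0 | 34.8 | 10.8 | 54.6 |
| noon | 50.0 | 0 | 0 | 34.5 | 10.8 | 54.7 |
| noon | 60.0 | 0 | 0 | 34.4 | 10.9 | 54.2 |
| autumn | 5.00 | 0 | 8.0 | 59.1 | 5.6 | 27.6 |
| autumn | 10.0 | 0.1 | 0.9 | 63.6 | 6.5 | 29.8 |
| autumn | 15.0 | 0.2 | 0 | 63.6 | 5.9 | 29.8 |
| autumn | 30.0 | 0 | 0 | 63.9 | 6.5 | 30.2 |
| autumn | 60.0 | 0.1 | 0.1 | 64.5 | 6.2 | 30.2 |

(standard deviation of a reading: 0.3 percentage points)

- in percentages every species weighs as the substrate in it: one side product counts as two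

* which of these there is most of at the end, counted by the substrate in it, north-west (other capture product / substrate / target / intermediate / side product)
* which of these there is most of at the end, counted by the substrate in it, east (other capture product / substrate / target / intermediate / side product)
* which of these there is most of at the end, counted by the substrate in it, south (other capture product / substrate / target / intermediate / side product)
* how much there is at the end of the one of these that leads, in percent of the substrate charged: north-west
* how much there is at the end of the one of these that leads, in percent of the substrate charged: east
* how much there is at the end of the one of these that leads, in percent of the substrate charged: south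

You can read that number from the two runs. Other capture product stands at 64.5 % in the autumn run, against 34.4 % in the noon run, with more second nucleophile charged, so I take it as the product of second nucleophile and target as the product of first. Side product holds two substrate units, and I count one of them as target consumed, which charges first nucleophile for it too. The last readings then give 0.922 for noon and 0.913 for autumn. Uncounted, they read 1.06 and 1.03, further apart, so I keep the counting. Their mean, 0.917, is my capture ratio (selectivity factor), a reading with its scatter.

Time is no question. Substrate at 8.0 % after 5.00 min in the autumn run means a half-life near 1.37 min, and 2.0 h is about 87.6 such half-lives.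

North-west looks nearly like noon, with second nucleophile raised from 0.67 equiv to 0.900 equiv. Yet the ratio times second nucleophile, 0.825, is still less than the 1.10 equiv of first, so I expect target ahead in north-west, as it is at noon. In east the product is 1.28, more than first, so I expect other capture product to lead there. A rough step of mine, taking both left fractions equal, borrowing side product from noon for north-west and from autumn for east and south, and then applying the ratio, gives target 49.1 % in north-west, and other capture product 50.7 % in east and 58.2 % in south.

The forecast, holding that “the target must come from the first nucleophile”, names the same leaders, at 49 %, 52.2 % and 60.9 %, though its ratio is about 1.04 against my 0.917.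

The flasks give target at 48.6 % in north-west, other capture product at 52.1 % in east and other capture product at 60.7 % in south.

    first nucleophile + intermediate → target (k = 4.90 L mol⁻¹ s⁻¹)
    substrate → intermediate (k = 0.00800 s⁻¹)
    substrate + target → side product (k = 0.0170 L mol⁻¹ s⁻¹)
    second nucleophile + intermediate → other capture product (k = 4.50 L mol⁻¹ s⁻¹)

In south at 0.0231 h, the half-life of intermediate by capture with second nucleophile alone is 0.015 min, against 1.4 min for substrate by its making of intermediate, and intermediate is made and used at a ratio of 0.994, its steady state. South's end amounts return a ratio of 0.918. For the neighbour of south with 0.280 equiv of first nucleophile, first let second nucleophile take the whole substrate: the ratio then puts the take of first nucleophile at about 14.8 % of the substrate charged, so my estimate of other capture product is near 85.2 %. That flask gives 85.9 %, with target at 11.6 %.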